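**Retrosynthetic overview**

1. The strategy rests on the lactone carbonyl carbon of the five-membered hydroxy lactone fused to ring B. It is bonded to C4', the ring carbon between the phenol carbon C5' and C3', which carries the lactol CH(OH) (ring B: C1' ester O, C2' ether O, C6' CH2OH). C4' carries bromine from the first ring B step and takes up CO last.
2. Target ⇐ lipase deacylation ⇐ acetonide hydrolysis ⇐ acylative dynamic kinetic resolution ⇐ racemic lactol ⇐ palladium-catalysed carbonylative annulation of the bis-acetonide bromo aldehyde depsidone with CO and water.
3. Bromo aldehyde depsidone ⇐ intramolecular Ullmann ether closure of a dibromo depside ⇐ Steglich ester of a ring A salicylic acid with a ring B phenol.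
4. Ring B ⇐ 2,6-dihydroxybenzaldehyde through symmetric dibromo intermediates: both bromines end ortho to the formyl group, one becomes the ether site and the other the CO site. Ring A ⇐ methyl orsellinate by ortho-formylation at C3.
5. Ring order: one benzodioxine acetonide on each arene, then the seven-membered depsidone ring (ester, then ether), last the five-membered lactol ring.

Key step: step 12

Assumption: the lactol carbon is taken to epimerise through the ring-opened formyl acid quickly with base but only slowly in neutral, water-poor media at or below 20 °C, so its S configuration is set in the last three steps and the free lactol is released last.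

Assumption: the (R) enantiomer of the isothiourea catalyst is taken to acylate the S lactol faster; if a trial on 3-hydroxyphthalide shows the opposite sense, the (S) catalyst is used in step 13 with nothing else changed.

**Ring A**

Step 1
Reactants: 1 methyl orsellinate
Product: 2 methyl haematommate (methyl 3-formyl-2,4-dihydroxy-6-methylbenzoate)
Conditions: Cl2CHOMe, TiCl4, CH2Cl2, −10 to 0 °C; then ice/aq. HCl
Reagents that add atoms: dichloromethyl methyl ether, COC(Cl)Cl; water, O
Why: Rieche formylation, in which TiCl4 chelates the C2 hydroxyl and the ester carbonyl and should steer the electrophile to C3, the carbon ortho to that hydroxyl and between the two oxygens, the aldehyde being unveiled on aqueous work-up.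

Step 2
Reactants: 2 methyl haematommate
Product: 3 methyl 2,4-dihydroxy-3-(hydroxymethyl)-6-methylbenzoate
Conditions: NaBH4, THF/EtOH, 0 °C; aq. NH4Cl
Reagents that add atoms: none
Why: Borohydride reduction of the aryl aldehyde, which leaves the hindered, hydrogen-bonded methyl ester untouched at 0 °C; the acid-sensitive triol is carried on crude.

Step 3
Reactants: 3 methyl 2,4-dihydroxy-3-(hydroxymethyl)-6-methylbenzoate
Product: 4 methyl 5-hydroxy-2,2,7-trimethyl-4H-1,3-benzodioxine-6-carboxylate
Conditions: Me2C(OMe)2, PPTS (cat.), acetone, 20 °C
Reagents that add atoms: 2,2-dimethoxypropane, COC(C)(C)OC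
Why: Acid-catalysed transketalisation (acetonide formation) under thermodynamic control should engage the C4 hydroxyl and the CH2OH, because the C2 hydroxyl stays locked in its hydrogen bond to the ester carbonyl.

Step 4
Reactants: 4 methyl 5-hydroxy-2,2,7-trimethyl-4H-1,3-benzodioxine-6-carboxylate
Product: 5 5-hydroxy-2,2,7-trimethyl-4H-1,3-benzodioxine-6-carboxylic acid
Conditions: KOH, DMSO/H2O, 70 °C; then 1 M HCl to pH 3, 0 °C
Reagents that add atoms: potassium hydroxide, [K+].[OH-]
Why: Saponification of the hindered salicylate needs hot KOH in aqueous DMSO, which the base-stable ketal tolerates, and a brief cold acidification spares the ketal and avoids decarboxylation.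

**Ring B**

Step 5
Reactants: 6 2,6-dihydroxybenzaldehyde
Product: 7 3,5-dibromo-2,6-dihydroxybenzaldehyde
Conditions: NBS (2.05 equiv), MeCN, 0 to 20 °C
Reagents that add atoms: N-bromosuccinimide, O=C1CCC(=O)N1Br
Why: Electrophilic aromatic bromination, in which C3 and C5 are each ortho to one hydroxyl and para to the other and are the only activated positions, so the symmetric dibromide should form.

Step 6
Reactants: 7 3,5-dibromo-2,6-dihydroxybenzaldehyde
Product: 8 4,6-dibromo-2-(hydroxymethyl)benzene-1,3-diol
Conditions: NaBH4 (excess), THF/EtOH, 0 to 20 °C; aq. NH4Cl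
Reagents that add atoms: none
Why: Borohydride reduction of the salicylaldehyde-type carbonyl, with the aryl bromides inert and blocking the ring positions through which the benzylic alcohol could self-condense.

Step 7
Reactants: 8 4,6-dibromo-2-(hydroxymethyl)benzene-1,3-diol
Product: 9 6,8-dibromo-2,2-dimethyl-4H-1,3-benzodioxin-5-ol
Conditions: Me2C(OMe)2, PPTS (cat.), acetone, 20 °C
Reagents that add atoms: 2,2-dimethoxypropane, COC(C)(C)OC
Why: Acetonide formation by transketalisation, in which closure onto either phenol of symmetric 8 gives the same benzodioxine and leaves one phenol free, the event that later tells the two bromines apart.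

Step 8
Reactants: 9 6,8-dibromo-2,2-dimethyl-4H-1,3-benzodioxin-5-ol
Product: 10 tert-butyl[(6,8-dibromo-2,2-dimethyl-4H-1,3-benzodioxin-5-yl)oxy]dimethylsilane
Conditions: TBSCl, imidazole, DMF, 20 °C
Reagents that add atoms: tert-butyldimethylsilyl chloride, CC(C)(C)[Si](C)(C)Cl
Why: Silylation of the remaining phenol removes the only acidic proton before the amide base is used.

Step 9
Reactants: 10 tert-butyl[(6,8-dibromo-2,2-dimethyl-4H-1,3-benzodioxin-5-yl)oxy]dimethylsilane
Product: 12 6,8-dibromo-5-hydroxy-2,2-dimethyl-4H-1,3-benzodioxine-7-carbaldehyde, via silyl ether aldehyde 11 (not isolated)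
Conditions: LiN(i-Pr)2, THF, −78 °C; DMF, −78 to −40 °C; AcOH, then Bu4NF, 0 °C
Reagents that add atoms: N,N-dimethylformamide, CN(C)C=O
Why: Deprotonative lithiation of the only ring hydrogen, acidified by its two flanking bromines as in the lithiation of 1,3-dibromobenzene, then formylation with DMF and fluoride desilylation in the same flask, the 2,6-dibromoaryllithium being kept at −78 °C so that it does not lose LiBr.

**Union and key step**

Step 10
Reactants: 5 5-hydroxy-2,2,7-trimethyl-4H-1,3-benzodioxine-6-carboxylic acid; 12 6,8-dibromo-5-hydroxy-2,2-dimethyl-4H-1,3-benzodioxine-7-carbaldehyde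
Product: 13 depside, 6,8-dibromo-7-formyl-2,2-dimethyl-4H-1,3-benzodioxin-5-yl 5-hydroxy-2,2,7-trimethyl-4H-1,3-benzodioxine-6-carboxylate
Conditions: DCC, DMAP (0.2 equiv), CH2Cl2, 0 to 20 °C
Reagents that add atoms: none
Why: Steglich esterification, in which the carbodiimide-activated salicylic acid acylates the single phenol of 12 while the chelated C2 hydroxyl of 5 stays passive, as in carbodiimide couplings used for depsides.

Step 11
Reactants: 13 depside
Product: 14 bis-acetonide bromo aldehyde depsidone (seven-membered ester/ether ring; ring B carries Br on C4' and CHO on C3')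
Conditions: CuI (20 mol %), N,N-dimethylglycine (40 mol %), Cs2CO3, dioxane, 90 °C, 0.01 M
Reagents that add atoms: none
Why: Intramolecular Ullmann diaryl ether synthesis, in which the ring A phenoxide can reach only the bromine ortho to the ester oxygen, a site also activated by the ortho formyl group, so the seven-membered ring closes there and the distal bromine is kept, high dilution holding back intermolecular coupling.

Step 12
Reactants: 14 bis-acetonide bromo aldehyde depsidone; 15 carbon monoxide
Product: 17 bis-acetonide lactol (racemic), via formyl acid 16 (not isolated)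
Conditions: Pd(OAc)2 (5 mol %), Xantphos (7.5 mol %), CO (1 atm), H2O (10 equiv), iPr2NEt (2 equiv), dioxane, 80 °C; then pH 4 buffer
Reagents that add atoms: carbon monoxide, [C-]#[O+]; water, O
Why: Pd(OAc)2 and Xantphos give zerovalent palladium, which adds oxidatively into the one remaining C–Br bond of ring B, made reactive by the ortho formyl group, and CO then inserts to give an aroyl palladium species. The hydrate of the neighbouring aldehyde (or water, followed by ring closure of formyl acid 16) delivers oxygen to the acyl carbon and the amine takes up HBr, which returns zerovalent palladium. The closest known reaction type is the palladium-catalysed carbonylative cyclisation of 2-bromobenzaldehydes to 3-hydroxy- and 3-alkoxyphthalides, a hydroxy- or alkoxycarbonylation with the aldehyde as internal partner. The five-membered lactol ring closes in a 5-exo-trig sense, the hydrate oxygen attacking the exocyclic acyl carbon. The lactol carbon is formed without control and is racemic, its enantiomers interconverting through 16, so its configuration is left to step 13. The step needs chemoselectivity for the C–Br bond over the depsidone ester and a fixed placement of the two oxidation levels: the ester carbonyl is shielded by its flanking methyl and aryloxy groups and meets only a hindered tertiary amine and a little water, the wide-bite-angle diphosphine lets the hindered bromide carbonylate at 1 atm, and because bromine marks the carbon next to the protected phenol while the formyl group already sits next to the diaryl ether carbon, the acid and aldehyde levels cannot be exchanged.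

**Stereocentre and deprotection**

Step 13
Reactants: 17 bis-acetonide lactol (racemic)
Product: 18 bis-acetonide (S)-lactol isobutyrate
Conditions: (R)-benzotetramisole (10 mol %), (i-PrCO)2O, iPr2NEt, CHCl3, 0 °C
Reagents that add atoms: isobutyric anhydride, CC(C)C(=O)OC(=O)C(C)C
Why: Acylative dynamic kinetic resolution of a 3-hydroxyphthalide-type lactol, run while the lactol hydroxyl is the only acylable group, in which the amine keeps the two lactol enantiomers in equilibrium through the formyl carboxylate and the chiral acyl isothiouronium ion acylates one of them faster, so the catalyst sets the S configuration at the acylal carbon.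

Step 14
Reactants: 18 bis-acetonide (S)-lactol isobutyrate
Product: 19 (S)-lactol isobutyrate with both phenols and both CH2OH groups free
Conditions: 1 M aq. HCl/THF (1:4), 20 °C
Reagents that add atoms: none
Why: Acid-catalysed ketal hydrolysis releases both phenol/benzyl alcohol pairs, while the acylal, whose oxocarbenium ion is destabilised by the lactone carbonyl, should survive dilute acid at room temperature with its configuration intact.

Step 15
Reactants: 19 (S)-lactol isobutyrate
Product: 20 target, (S)-lactol
Conditions: immobilised Candida antarctica lipase B, n-BuOH, 2-MeTHF, 20 °C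
Reagents that add atoms: none
Why: Lipase-catalysed alcoholysis (transesterification) of the activated acylal ester, in which the serine attacks the isobutyryl carbonyl, so the C–O bond at the stereocentre is not broken and the S lactol is released with retention in a neutral, water-poor medium in which ring opening is slow.

**Compound list**

1 | methyl orsellinate | COC(=O)c1c(C)cc(O)cc1O | starting material
2 | methyl haematommate | COC(=O)c1c(C)cc(O)c(C=O)c1O | intermediate
3 | methyl 2,4-dihydroxy-3-(hydroxymethyl)-6-methylbenzoate | COC(=O)c1c(C)cc(O)c(CO)c1O | intermediate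
4 | methyl 5-hydroxy-2,2,7-trimethyl-4H-1,3-benzodioxine-6-carboxylate | COC(=O)c1c(C)cc2OC(C)(C)OCc2c1O | intermediate
5 | 5-hydroxy-2,2,7-trimethyl-4H-1,3-benzodioxine-6-carboxylic acid | Cc1cc2OC(C)(C)OCc2c(O)c1C(=O)O | intermediate
6 | 2,6-dihydroxybenzaldehyde | O=Cc1c(O)cccc1O | starting material
7 | 3,5-dibromo-2,6-dihydroxybenzaldehyde | O=Cc1c(O)c(Br)cc(Br)c1O | intermediate
8 | 4,6-dibromo-2-(hydroxymethyl)benzene-1,3-diol | OCc1c(O)c(Br)cc(Br)c1O | intermediate
9 | 6,8-dibromo-2,2-dimethyl-4H-1,3-benzodioxin-5-ol | CC1(C)OCc2c(O)c(Br)cc(Br)c2O1 | intermediate
10 | tert-butyl[(6,8-dibromo-2,2-dimethyl-4H-1,3-benzodioxin-5-yl)oxy]dimethylsilane | CC1(C)OCc2c(O[Si](C)(C)C(C)(C)C)c(Br)cc(Br)c2O1 | intermediate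
11 | 6,8-dibromo-5-[(tert-butyldimethylsilyl)oxy]-2,2-dimethyl-4H-1,3-benzodioxine-7-carbaldehyde | CC1(C)OCc2c(O[Si](C)(C)C(C)(C)C)c(Br)c(C=O)c(Br)c2O1 | intermediate
12 | 6,8-dibromo-5-hydroxy-2,2-dimethyl-4H-1,3-benzodioxine-7-carbaldehyde | CC1(C)OCc2c(O)c(Br)c(C=O)c(Br)c2O1 | intermediate
13 | depside, 6,8-dibromo-7-formyl-2,2-dimethyl-4H-1,3-benzodioxin-5-yl 5-hydroxy-2,2,7-trimethyl-4H-1,3-benzodioxine-6-carboxylate | Cc1cc2OC(C)(C)OCc2c(O)c1C(=O)Oc1c(Br)c(C=O)c(Br)c2OC(C)(C)OCc12 | intermediate
14 | bis-acetonide bromo aldehyde depsidone | Cc1cc2OC(C)(C)OCc2c2c1C(=O)Oc1c3COC(C)(C)Oc3c(Br)c(C=O)c1O2 | intermediate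
15 | carbon monoxide | [C-]#[O+] | starting material
16 | bis-acetonide formyl acid (ring-opened form of 17) | Cc1cc2OC(C)(C)OCc2c2c1C(=O)Oc1c3COC(C)(C)Oc3c(C(=O)O)c(C=O)c1O2 | intermediate
17 | bis-acetonide lactol, racemic | Cc1cc2OC(C)(C)OCc2c2c1C(=O)Oc1c3COC(C)(C)Oc3c3c(c1O2)C(O)OC3=O | intermediate
18 | bis-acetonide (S)-lactol isobutyrate | Cc1cc2OC(C)(C)OCc2c2c1C(=O)Oc1c3COC(C)(C)Oc3c3c(c1O2)[C@@H](OC(=O)C(C)C)OC3=O | intermediate
19 | (S)-lactol isobutyrate, acetonides removed | Cc1cc(O)c(CO)c2c1C(=O)Oc1c(CO)c(O)c3c(c1O2)[C@@H](OC(=O)C(C)C)OC3=O | intermediate
20 | target, (S)-lactol | Cc1cc(O)c(CO)c2c1C(=O)Oc1c(CO)c(O)c3c(c1O2)[C@@H](O)OC3=O | target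

**Count and risks**

Total step count: 15. Longest linear sequence: 11 steps (steps 5 to 9, then 10 to 15).

Steps most likely to fail:

Step 12. Oxidative addition at the doubly ortho-substituted C–Br bond may be slower than opening of the depsidone ester by water and amine at 80 °C, or bromine may be lost by reduction. Fallback (sets out from 14, returns at 17): water is taken out of the palladium step. 14 is carbonylated without CO gas with phenyl formate (Pd(OAc)2, P(t-Bu)3·HBF4, Et3N, MeCN, 80 °C; the formate breaks down to CO and phenol in the flask) to give the phenyl ester of the formyl acid F1. This ester is hydrolysed at 20 °C in THF/aqueous NaHCO3, where the hydrate of the ortho formyl group acts as a neighbouring nucleophile and should make this aryl ester far more labile than the shielded depsidone ester. Acidification to pH 4 closes the acid to 17.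

Step 11. Closure at the crowded bromide may be slower than cleavage or transesterification of the activated aryl ester by carbonate and phenoxide, and copper may also remove the distal bromine by reduction. Fallback (sets out from 12 and 4, returns at 14): the ether is made before the ester, the classical order for depsidones. 12 is capped as its methoxymethyl ether F2 (MOMCl, iPr2NEt, CH2Cl2). F2 and the ring A phenol 4 are joined by an intermolecular Ullmann condensation (CuI, N,N-dimethylglycine, Cs2CO3, dioxane, 100 °C). This may take place at either bromine and so gives the diaryl ether at the carbon beside the acetonide oxygen F3 together with the regioisomeric diaryl ether at the carbon beside the MOM ether F4. Aqueous HCl in THF removes the MOM group and all acetonides, after which the two sides of ring B differ only by the ether, so F3 and F4 converge on the one methyl ester F5. KOH in aqueous DMSO gives the seco acid F6. DCC at high dilution closes the seven-membered lactone onto the only phenol ortho to the ether oxygen to give the acetonide-free depsidone F7. Me2C(OMe)2/PPTS then rebuilds both acetonides, each CH2OH having a single free phenol beside it, and gives 14.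

Step 15. Once the acyl group is off, the lactol may lose its configuration by ring-chain tautomerism during the enzymatic step or the isolation, and the acyl-enzyme may pass the isobutyryl group on to a CH2OH group. Fallback (sets out from 17, returns at 20): the configuration is set by separation. 17 is freed from both acetonides with 1 M aq. HCl/THF to give the racemic lactol F8. The enantiomers are separated by preparative chromatography on an immobilised polysaccharide chiral phase with an acidified, non-nucleophilic eluent at low temperature. The S enantiomer is 20; the R enantiomer is racemised with a trace of amine and passed through the column again.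

**Further compounds**

F1 | step 12 | phenyl ester of the bis-acetonide formyl acid | Cc1cc2OC(C)(C)OCc2c2c1C(=O)Oc1c3COC(C)(C)Oc3c(C(=O)Oc3ccccc3)c(C=O)c1O2
F2 | step 11 | 6,8-dibromo-5-(methoxymethoxy)-2,2-dimethyl-4H-1,3-benzodioxine-7-carbaldehyde | CC1(C)OCc2c(OCOC)c(Br)c(C=O)c(Br)c2O1
F3 | step 11 | diaryl ether, ring A oxygen on the ring B carbon beside the acetonide oxygen | COC(=O)c1c(C)cc2OC(C)(C)OCc2c1Oc1c(C=O)c(Br)c(OCOC)c2COC(C)(C)Oc12
F4 | step 11 | regioisomeric diaryl ether, ring A oxygen on the ring B carbon beside the MOM ether | COC(=O)c1c(C)cc2OC(C)(C)OCc2c1Oc1c(OCOC)c2COC(C)(C)Oc2c(Br)c1C=O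
F5 | step 11 | deprotected diaryl ether methyl ester | COC(=O)c1c(C)cc(O)c(CO)c1Oc1c(C=O)c(Br)c(O)c(CO)c1O
F6 | step 11 | seco acid | Cc1cc(O)c(CO)c(Oc2c(C=O)c(Br)c(O)c(CO)c2O)c1C(=O)O
F7 | step 11 | acetonide-free bromo aldehyde depsidone | Cc1cc(O)c(CO)c2c1C(=O)Oc1c(CO)c(O)c(Br)c(C=O)c1O2
F8 | step 15 | racemic lactol (racemic target) | Cc1cc(O)c(CO)c2c1C(=O)Oc1c(CO)c(O)c3c(c1O2)C(O)OC3=O
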